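(Readings and results are calculated for substances that don't exist; scatter was added.)

One percentage point of these readings is 0.400 mM of substrate.

| setting | dawn | summer | north | south-west | north-west |
|---|---|---|---|---|---|
| E | 20 mM | 20 mM | 20 mM | 20 mM | 20 mM |
| G | 20 mM | 20 mM | 20 mM | 20 mM | 20 mM |
| L | 3 mM | 33 mM | 5.00 mM | 15.0 mM | 50.0 mM |
| J | 2 mM | 2 mM | 2.0 mM | 2.0 mM | 2.0 mM |
| remark | run made earlier | run made earlier |  |  |  |
| time |  |  | 3.0 h | 3.0 h | 3.0 h |

- dawn (time / h: X / %, D / %): 0.833: 4.9, 0.2; 1.50: 5.5, 0; 2.50: 6.6, 0; 3.00: 7.1, 0
- summer (time / h: X / %, D / %): 0.250: 18.6, 1.2; 0.500: 28.3, 1.6; 1.33: 41.7, 3.0; 3.00: 47.7, 4.0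

(each reading ± 0.5 percentage points)

- J is single-handed; E and G are mirror images of each other, charged as a racemate, each of them at the stated concentration
- an excess is the difference of the two amounts in percent of their sum
- "hardly changes" means that all values lie within two and a half points (for a concentration: within two and a half percent of the largest)

- excess of X over D at the end for north, south-west, north-west, in this order
- the course of these numbers from the first flask to the last (falls, then rises / hardly changes / rises all the way / rises, then falls / falls all the way)

Dawn's last X is 2.84 mM against 3 mM of L, so we take one L per product, with L the limiting reagent in dawn.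

E and G meet the same L and the same J, and each falls in proportion to its own amount. So we divide one rate by the other, and time drops out:

ln(fraction of E left) / ln(fraction of G left) = constant

Summer's last reading leaves 4.60% of E and 92.0% of G, which gives 36.9. This ratio of logarithms is the selectivity factor.

The same reading gives the rate constant of E with L, from the second-order integrated form: 0.0568 mM⁻¹ h⁻¹. We charge the L used to E, reckon X in each flask at 3.0 h, and let the factor turn the E left into D:

north: X 4.70 mM, D 0.145 mM, excess 94.0%

south-west: X 12.6 mM, D 0.535 mM, excess 91.9%

north-west: X 19.9 mM, D 2.82 mM, excess 75.2%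

The weak link is the factor, since summer's D of 4.0% carries a scatter of 0.5 percentage points. Summer's reading at 1.33 h gives 29.0, and with it the excesses become 92.5%, 89.8% and 70.0%, which still fall. We commit to the excesses reckoned with 36.9, because summer's D at 3.00 h is larger than at 1.33 h, and to a steady fall.

The forecast gives 94%, 91% and 74%, falls all the way, because “G keeps reacting, so the excess falls throughout”; in north-west it lies 1.2 points below ours.

The flasks give 94.7%, 92.8% and 77.6%: the row falls all the way.

    L + J + E → J + X (k = 12.0 M⁻² s⁻¹)
    L + J + G → J + D (k = 0.290 M⁻² s⁻¹)
    J ⇌ Q (K = 0.490, k = 0.00150 s⁻¹)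

The steps to X and to D both run through J, so the division holds the same J above and below; in north-west J stands at 67.1% of the catalyst charged after 1.50 h and 67.1% after 3.00 h, with Q at 32.9%. North-west ends with 0.39% of its E, which the factor 36.9 turns into 86.0% of G left, and the flask holds 87%. South-west ends with 38% of its E, which gives 97.4% of G, and the flask holds 98%.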